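**Plan**

- The target is a 16-membered ring through four arenes: ring A (biaryl ring, OH para to the biaryl bond), ring B (OH next to the diaryl ether oxygen), ring C (para-phenylene) and ring D (biaryl ring, OH ortho to the biaryl bond). They are joined by the A–D biaryl bond, the B–O–C ether and two CH2–CH2 bridges (A–B and C–D).
- Cuts, last-formed bond first: the three O–CH3 bonds, a benzylic C–OH bond, then the CH2–CH2 bond of the C–D bridge. This bond links the benzylic carbon on ring C to the benzylic carbon on ring D, which is what a benzyl–O–benzyl unit gives when one benzyl group shifts from oxygen to the other, lithiated benzylic carbon. Further back: one CH2–O bond of that ether, the aryl–O bond of the B–O–C ether, the A–B bridge and the A–D biaryl bond.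
- Forward: Suzuki coupling (A–D), Wittig olefination and hydrogenation (A–B bridge), ester reduction, SNAr (ring C), chloride and alcohol adjustment, Williamson closure of a 17-membered dibenzyl ether, [1,2]-Wittig contraction to the 16-membered carbocycle, ionic deoxygenation, demethylation. The three methyl ethers are the only protecting groups.
- Stereochemistry: the target has no stereocentre. The carbinol carbon formed in the contraction is racemic and is removed in the following step.

Key step: step 10

Remark: the target SMILES defines no stereo element, so the biaryl axis of the macrocycles is not treated as stereogenic. Compounds 1, 2, 4 and 10 are taken to be catalogue chemicals.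

**Route**

Step 1
Reactants: 1 methyl 2-bromo-3-methoxybenzoate; 2 (2-formyl-4-methoxyphenyl)boronic acid
Product: 3 methyl 2'-formyl-4',6-dimethoxy-[1,1'-biphenyl]-2-carboxylate
Conditions: Pd(OAc)2 (cat.), SPhos (cat.), K3PO4, toluene/H2O, 90 °C
Reagents that add atoms: none
Why: Suzuki–Miyaura coupling, in which the ortho ester speeds oxidative addition of the hindered bromide to zerovalent palladium, the bulky biarylphosphine suits a tri-ortho-substituted biaryl and an excess of 2 offsets protodeboronation; the ester (ring D) and the aldehyde (ring A) keep the two benzylic carbons apart by oxidation level.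

Step 2
Reactants: 4 (3-hydroxy-4-methoxyphenyl)methanol
Product: 5 (3-hydroxy-4-methoxybenzyl)triphenylphosphonium bromide
Conditions: PPh3·HBr, MeCN, reflux
Reagents that add atoms: triphenylphosphine hydrobromide, [Br-].[PH+](c1ccccc1)(c1ccccc1)c1ccccc1
Why: Direct phosphonium salt formation from a donor-substituted benzylic alcohol, which is protonated, substituted by bromide and then by PPh3, while the phenol stays untouched.

Step 3
Reactants: 3 biaryl ester aldehyde; 5 phosphonium bromide
Product: 7 methyl 2'-[2-(3-hydroxy-4-methoxyphenyl)ethenyl]-4',6-dimethoxy-[1,1'-biphenyl]-2-carboxylate (E/Z mixture), via phosphonium ylide 6 (not isolated)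
Conditions: 5, LiN(SiMe3)2 (2 equiv per 5), THF, 0 °C; then 3, 0 °C to rt; then H2O
Reagents that add atoms: none
Why: Wittig olefination, in which two equivalents of base give the phenoxide-bearing semi-stabilised ylide 6 that attacks the aryl aldehyde and not the hindered ester; the alkene geometry is irrelevant because the double bond is saturated next.

Step 4
Reactants: 7 stilbene ester
Product: 8 methyl 2'-[2-(3-hydroxy-4-methoxyphenyl)ethyl]-4',6-dimethoxy-[1,1'-biphenyl]-2-carboxylate
Conditions: H2 (1 atm), Pd/C, EtOAc, rt
Reagents that add atoms: none
Why: Catalytic hydrogenation of a stilbene double bond; no benzylic C–O bond is present at this stage, so hydrogenolysis cannot interfere.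

Step 5
Reactants: 8 bibenzyl ester
Product: 9 5-{2-[2'-(hydroxymethyl)-4,6'-dimethoxy-[1,1'-biphenyl]-2-yl]ethyl}-2-methoxyphenol
Conditions: LiAlH4, THF, 0 °C to rt; then H2O
Reagents that add atoms: none
Why: LiAlH4 reduction of an aryl ester to the benzylic alcohol; the phenol only consumes one hydride as its aluminate and returns on work-up.

Step 6
Reactants: 9 phenol alcohol; 10 4-fluorobenzaldehyde
Product: 11 4-(5-{2-[2'-(hydroxymethyl)-4,6'-dimethoxy-[1,1'-biphenyl]-2-yl]ethyl}-2-methoxyphenoxy)benzaldehyde
Conditions: K2CO3, DMF, 120 °C
Reagents that add atoms: none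
Why: SNAr on a para-formyl-activated fluoroarene; K2CO3 deprotonates the phenol but not the benzylic alcohol, so only the aryl ether forms and rings C and D end up at different oxidation levels (CHO against CH2OH).

Step 7
Reactants: 11 hydroxy aldehyde
Product: 12 4-(5-{2-[2'-(chloromethyl)-4,6'-dimethoxy-[1,1'-biphenyl]-2-yl]ethyl}-2-methoxyphenoxy)benzaldehyde
Conditions: SOCl2, CH2Cl2, 0 °C to rt
Reagents that add atoms: thionyl chloride, O=S(Cl)Cl
Why: Deoxychlorination of a primary benzylic alcohol through its chlorosulfite; the aryl aldehyde, the methyl ethers and the diaryl ether do not react at this temperature.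

Step 8
Reactants: 12 chloro aldehyde
Product: 13 [4-(5-{2-[2'-(chloromethyl)-4,6'-dimethoxy-[1,1'-biphenyl]-2-yl]ethyl}-2-methoxyphenoxy)phenyl]methanol
Conditions: NaBH4, THF/MeOH, 0 °C
Reagents that add atoms: none
Why: NaBH4 reduction of the aldehyde, which is much faster at 0 °C than hydride or methanol attack on the ortho-arylated benzylic chloride.

Step 9
Reactants: 13 chloro alcohol
Product: 14 17-membered macrocyclic dibenzyl ether (ring C–CH2–O–CH2–ring D; three OMe groups)
Conditions: NaH, n-Bu4NI (cat.), THF, 60 °C, slow addition of 13 (high dilution)
Reagents that add atoms: none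
Why: Intramolecular Williamson etherification, in which the ring C benzylic alkoxide displaces the ring D benzylic halide (activated in the flask as the iodide) and slow addition keeps ring closure ahead of intermolecular alkylation.

Step 10
Reactants: 14 macrocyclic dibenzyl ether
Product: 16 racemic macrocyclic 1,2-diarylethanol (16-membered ring; OH on the benzylic carbon attached to ring D), via lithiated ether 15 (not isolated)
Conditions: n-BuLi (3 equiv), THF, −78 °C to rt; then H2O
Reagents that add atoms: none
Why: n-BuLi removes a proton from an ether CH2, which is activated by both an arene and the oxygen, and the resulting α-alkoxybenzyllithium 15 undergoes C–O homolysis to a ketyl radical anion and a benzyl radical that recombine at carbon; this is the [1,2]-Wittig rearrangement, known for dibenzyl ether itself (to 1,2-diphenylethanol) and for cyclic benzylic ethers, which contract by one atom. The 16-membered carbocycle is therefore formed by contraction of the 17-membered ether through a 1,2-shift and not by closure of an open chain, and because the two radical centres remain tied together by the rest of the macrocycle, recombination should be the productive path. The carbinol centre arises without a controlling element, so 16 is racemic, which is of no consequence because step 11 removes the centre. The chemoselectivity needed is α-oxy benzylic deprotonation in preference to ortho-lithiation beside the methoxy groups and to metalation of the A–B bridge; the double activation of the ether CH2 groups, THF without a diamine additive and low temperature should secure it. Of the two ether CH2 groups, the one on ring D should be the more acidic (inductive pull of the meta methoxy group and of the ortho aryl ring, against the donor para aryloxy group on ring C), and the 4-aryloxybenzyl group that then migrates is a well-stabilised radical, so 16 is the expected regioisomer. This preference need not be complete, since a shift in the opposite sense only places the hydroxyl on the neighbouring bridge carbon, from which step 11 removes it to give the same bibenzyl 17.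

Step 11
Reactants: 16 macrocyclic carbinol
Product: 17 trimethyl ether of the target
Conditions: Et3SiH, CF3CO2H (excess), CH2Cl2, 0 °C to rt
Reagents that add atoms: none
Why: Ionic hydrogenation, in which CF3CO2H ionises the benzylic carbinol and Et3SiH delivers hydride to the cation; any stilbene formed by proton loss should be re-protonated to the cation stabilised by the para aryloxy group on ring C and reduced as well, a hydroxyl on either bridge carbon is removed alike, and the methyl ethers and the diaryl ether are inert.

Step 12
Reactants: 17 trimethyl ether of the target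
Product: 18 target
Conditions: BBr3, CH2Cl2, −78 °C to rt; then H2O
Reagents that add atoms: none
Why: Lewis-acid cleavage of the three aryl methyl ethers by BBr3 (bromide attacks the methyl group of the boron-complexed ether), which leaves the diaryl ether and the bibenzyl bridges intact.

**Compound list**

1 | methyl 2-bromo-3-methoxybenzoate | COC(=O)c1cccc(OC)c1Br | starting material
2 | (2-formyl-4-methoxyphenyl)boronic acid | COc1ccc(B(O)O)c(C=O)c1 | starting material
3 | methyl 2'-formyl-4',6-dimethoxy-[1,1'-biphenyl]-2-carboxylate | COC(=O)c1cccc(OC)c1-c1ccc(OC)cc1C=O | intermediate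
4 | (3-hydroxy-4-methoxyphenyl)methanol | COc1ccc(CO)cc1O | starting material
5 | (3-hydroxy-4-methoxybenzyl)triphenylphosphonium bromide | COc1ccc(C[P+](c2ccccc2)(c2ccccc2)c2ccccc2)cc1O.[Br-] | intermediate
6 | lithium 2-methoxy-5-[(triphenylphosphoranylidene)methyl]phenoxide (ylide, not isolated) | COc1ccc(C=P(c2ccccc2)(c2ccccc2)c2ccccc2)cc1[O-].[Li+] | intermediate
7 | methyl 2'-[2-(3-hydroxy-4-methoxyphenyl)ethenyl]-4',6-dimethoxy-[1,1'-biphenyl]-2-carboxylate (E/Z mixture) | COC(=O)c1cccc(OC)c1-c1ccc(OC)cc1C=Cc1ccc(OC)c(O)c1 | intermediate
8 | methyl 2'-[2-(3-hydroxy-4-methoxyphenyl)ethyl]-4',6-dimethoxy-[1,1'-biphenyl]-2-carboxylate | COC(=O)c1cccc(OC)c1-c1ccc(OC)cc1CCc1ccc(OC)c(O)c1 | intermediate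
9 | 5-{2-[2'-(hydroxymethyl)-4,6'-dimethoxy-[1,1'-biphenyl]-2-yl]ethyl}-2-methoxyphenol | OCc1cccc(OC)c1-c1ccc(OC)cc1CCc1ccc(OC)c(O)c1 | intermediate
10 | 4-fluorobenzaldehyde | O=Cc1ccc(F)cc1 | starting material
11 | 4-(5-{2-[2'-(hydroxymethyl)-4,6'-dimethoxy-[1,1'-biphenyl]-2-yl]ethyl}-2-methoxyphenoxy)benzaldehyde | OCc1cccc(OC)c1-c1ccc(OC)cc1CCc1ccc(OC)c(Oc2ccc(C=O)cc2)c1 | intermediate
12 | 4-(5-{2-[2'-(chloromethyl)-4,6'-dimethoxy-[1,1'-biphenyl]-2-yl]ethyl}-2-methoxyphenoxy)benzaldehyde | ClCc1cccc(OC)c1-c1ccc(OC)cc1CCc1ccc(OC)c(Oc2ccc(C=O)cc2)c1 | intermediate
13 | [4-(5-{2-[2'-(chloromethyl)-4,6'-dimethoxy-[1,1'-biphenyl]-2-yl]ethyl}-2-methoxyphenoxy)phenyl]methanol | ClCc1cccc(OC)c1-c1ccc(OC)cc1CCc1ccc(OC)c(Oc2ccc(CO)cc2)c1 | intermediate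
14 | 17-membered macrocyclic dibenzyl ether, trimethyl ether | COc1ccc2c(c1)CCc1ccc(OC)c(c1)Oc1ccc(cc1)COCc1cccc(OC)c1-2 | intermediate
15 | macrocyclic ether lithiated at the benzylic carbon on ring D (not isolated) | COc1ccc2c(c1)CCc1ccc(OC)c(c1)Oc1ccc(cc1)COC([Li])c1cccc(OC)c1-2 | intermediate
16 | macrocyclic 1,2-diarylethanol, OH on the ring D benzylic carbon (racemic) | COc1ccc2c(c1)CCc1ccc(OC)c(c1)Oc1ccc(cc1)CC(O)c1cccc(OC)c1-2 | intermediate
17 | trimethyl ether of the target | COc1ccc2c(c1)CCc1ccc(OC)c(c1)Oc1ccc(cc1)CCc1cccc(OC)c1-2 | intermediate
18 | target | Oc1ccc2c(c1)CCc1ccc(O)c(c1)Oc1ccc(cc1)CCc1cccc(O)c1-2 | target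

**Count and risks**

Total steps: 12. Longest linear sequence: 11 steps (steps 1 and 3 to 12; step 2 is a one-step side branch).

Step 10, the ring contraction. Metalation may take place on an arene next to a methoxy group instead of at the ether CH2, or the lithiated ether may fragment instead of recombining, so that no C–C bond forms. The fallback gives up the contraction and closes the 16-membered ring directly at the same C–D bridge. It sets out from chloro aldehyde 12: PPh3 in refluxing MeCN should give the phosphonium chloride F1. NaOMe in CH2Cl2/MeOH at high dilution should then close the ring by intramolecular Wittig olefination onto the ring C aldehyde, giving the macrocyclic stilbene F2 as an E/Z mixture. Hydrogenation (H2, Pd/C, EtOAc) would saturate the bridge, and the sequence comes back to the route at 17.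

Step 9, the macrocyclic etherification. Displacement at the ortho-arylated benzylic chloride is slow, so intermolecular alkylation may outrun ring closure and give oligomeric ethers. The fallback forms the other C–O bond of the ether by capture of an oxocarbenium ion. It sets out from hydroxy aldehyde 11: Et3SiCl and imidazole in CH2Cl2 should give the triethylsilyl ether F3. Intramolecular reductive etherification (Et3SiH, BiBr3 (cat.), MeCN, high dilution, 0 °C to rt) would then join the ring C aldehyde carbon to the ring D benzylic oxygen, and the sequence comes back to the route at 14.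

Step 11, the ionic deoxygenation. Ionisation on the ring D side lacks a para donor and may be slow, so the alcohol may be held up as its trifluoroacetate, or the cation may be lost to arylation by a neighbouring electron-rich ring. The fallback is a radical deoxygenation (Barton–McCombie) that avoids the cation. It sets out from carbinol 16: NaH, CS2 and then MeI in THF should give the S-methyl xanthate F4. Bu3SnH with AIBN in toluene at 110 °C would reduce it through the benzylic radical, and the sequence comes back to the route at 17.

**Further compounds**

F1 | step 10 | {[2'-(2-{3-(4-formylphenoxy)-4-methoxyphenyl}ethyl)-4',6-dimethoxy-[1,1'-biphenyl]-2-yl]methyl}triphenylphosphonium chloride | [Cl-].c1ccccc1[P+](c1ccccc1)(c1ccccc1)Cc1cccc(OC)c1-c1ccc(OC)cc1CCc1ccc(OC)c(Oc2ccc(C=O)cc2)c1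
F2 | step 10 | 16-membered macrocyclic stilbene with CH=CH between rings C and D, trimethyl ether (E/Z mixture) | COc1ccc2c(c1)CCc1ccc(OC)c(c1)Oc1ccc(cc1)C=Cc1cccc(OC)c1-2
F3 | step 9 | triethylsilyl ether of 11 | CC[Si](CC)(CC)OCc1cccc(OC)c1-c1ccc(OC)cc1CCc1ccc(OC)c(Oc2ccc(C=O)cc2)c1
F4 | step 11 | S-methyl xanthate of 16 (racemic) | COc1ccc2c(c1)CCc1ccc(OC)c(c1)Oc1ccc(cc1)CC(OC(=S)SC)c1cccc(OC)c1-2
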